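Ring C is a benzo-fused 2,3-dihydropyran-4-one, so it is disconnected like an aldehyde–diene pyranone annulation: C2–C3 by aldol addition and O1–C8a by addition–elimination at ring A. C8a lies ortho to the C4 carbonyl and meta to both oxygens at C5 and C7, so a fluoride there is activated for SNAr. The key step joins, in one flask, the trimethylsilyl enol ether of a 2-fluoroacetophenone already carrying the (R)-lavandulyl chain with MOM-protected salicylaldehyde: a catalytic enantioselective Mukaiyama aldol sets C2, then fluoride unmasks the silyl aldolate, whose alkoxide displaces the C8a fluoride and releases fluoride again to carry the chain.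

Key step: step 10

Remark: flavanone numbering is used (O1, C2, C3, C4, C4a, C5–C8, C8a; ring A = benzo ring, ring B = 2-aryl group, ring C = pyranone ring).

Assumption: the oxazaborolidinone made from N-tosyl-D-tryptophan is taken to direct the enol silane to the Si face of aldehyde 19 (giving 2S). If a model aldol with benzaldehyde shows the opposite sense, the L-tryptophan-derived catalyst is used with no other change.

Assumption: 2-(methoxymethoxy)benzaldehyde 19 is taken as a commercial material.

Step 1
Reactants: 1 2,6-difluoro-4-hydroxybenzonitrile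
Product: 2 2,6-difluoro-4-(methoxymethoxy)benzonitrile
Conditions: MOMCl, iPr2NEt, CH2Cl2, 0 °C → rt
Reagents that add atoms: chloromethyl methyl ether (MOMCl), COCCl
Why: O-alkylation of the acidic phenol (Williamson-type acetal formation); the MOM ether tolerates the methoxide, amide-base and organolithium steps that follow and is removed only at the end.

Step 2
Reactants: 2 2,6-difluoro-4-(methoxymethoxy)benzonitrile
Product: 3 2-fluoro-6-methoxy-4-(methoxymethoxy)benzonitrile
Conditions: NaOMe (1.0 equiv), MeOH/THF, 0 °C → rt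
Reagents that add atoms: sodium methoxide, C[O-].[Na+]
Why: SNAr; both fluorides are ortho to the nitrile and equivalent by symmetry, and one equivalent of methoxide should stop at mono-substitution because the new methoxy group, conjugated with the nitrile, lowers the reactivity of the remaining fluoride.

Step 3
Reactants: 4 (4S)-4-benzyl-1,3-oxazolidin-2-one; 5 3-methylbut-2-enoyl chloride
Product: 7 (4S)-4-benzyl-3-(3-methylbut-2-enoyl)-1,3-oxazolidin-2-one, via N-lithio oxazolidinone 6 (not isolated)
Conditions: n-BuLi, THF, −78 °C; then 5, −78 → 0 °C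
Reagents that add atoms: none
Why: N-acylation of the lithiated oxazolidinone at low temperature (standard loading of the auxiliary), which avoids the amine-base conditions that deconjugate the enoyl chloride.

Step 4
Reactants: 7 (4S)-4-benzyl-3-(3-methylbut-2-enoyl)-1,3-oxazolidin-2-one; 8 1-bromo-3-methylbut-2-ene
Product: 10 (4S)-4-benzyl-3-[(2S)-5-methyl-2-(prop-1-en-2-yl)hex-4-enoyl]-1,3-oxazolidin-2-one, via sodium dienolate 9 (not isolated)
Conditions: NaHMDS (1.05 equiv), THF, −78 °C; then 8, −78 → −40 °C; cold NH4Cl quench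
Reagents that add atoms: none
Why: Auxiliary-controlled (Evans-type) deconjugative alkylation; γ-deprotonation gives the chelated (Z)-dienolate 9, which reacts at C-α with the allylic bromide on the face opposite the benzyl group, setting the (2S) centre of 10 (the later 2R centre of the lavandulyl chain) and leaving the isopropenyl group out of conjugation.

Step 5
Reactants: 10 (4S)-4-benzyl-3-[(2S)-5-methyl-2-(prop-1-en-2-yl)hex-4-enoyl]-1,3-oxazolidin-2-one
Product: 11 (2S)-5-methyl-2-(prop-1-en-2-yl)hex-4-en-1-ol ((S)-lavandulol)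
Conditions: LiBH4, MeOH (1 equiv), Et2O, 0 °C
Reagents that add atoms: none
Why: Reductive cleavage of the imide by LiBH4 at the exocyclic carbonyl should give the primary alcohol without touching the alkenes or epimerising the allylic α-centre, and returns the auxiliary.

Step 6
Reactants: 11 (2S)-5-methyl-2-(prop-1-en-2-yl)hex-4-en-1-ol
Product: 12 (2S)-5-methyl-2-(prop-1-en-2-yl)hex-4-en-1-yl trifluoromethanesulfonate
Conditions: Tf2O, pyridine, CH2Cl2, −78 → −30 °C; cold pentane/silica filtration, used at once
Reagents that add atoms: trifluoromethanesulfonic anhydride (Tf2O), O=S(=O)(OS(=O)(=O)C(F)(F)F)C(F)(F)F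
Why: O-sulfonylation of the primary alcohol; a triflate is chosen because it alkylates an aryllithium at −78 °C, and it is kept cold and used at once since it is homoallylic.

Step 7
Reactants: 3 2-fluoro-6-methoxy-4-(methoxymethoxy)benzonitrile; 12 (2S)-5-methyl-2-(prop-1-en-2-yl)hex-4-en-1-yl trifluoromethanesulfonate
Product: 14 2-fluoro-6-methoxy-4-(methoxymethoxy)-3-[(2R)-5-methyl-2-(prop-1-en-2-yl)hex-4-en-1-yl]benzonitrile, via aryllithium 13 (not isolated)
Conditions: LiTMP (1.05 equiv), THF, −78 °C; then 12 (1.2 equiv), −78 °C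
Reagents that add atoms: none
Why: Directed ortho-metalation under acidity control (LiTMP removes the proton flanked by fluorine and the MOM-oxy group, not the one between the two ethers, and the hindered amide spares the nitrile), then SN2 alkylation of aryllithium 13 by the primary triflate below the temperature at which 13 loses LiF; the stereocentre is β to the reacting carbon and is not touched.

Step 8
Reactants: 14 2-fluoro-6-methoxy-4-(methoxymethoxy)-3-[(2R)-5-methyl-2-(prop-1-en-2-yl)hex-4-en-1-yl]benzonitrile
Product: 16 1-{2-fluoro-6-methoxy-4-(methoxymethoxy)-3-[(2R)-5-methyl-2-(prop-1-en-2-yl)hex-4-en-1-yl]phenyl}ethan-1-one, via N-lithio ketimine 15 (not isolated)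
Conditions: MeLi, Et2O/THF, 0 °C → rt; then 1 M aq. HCl, THF, 0 °C
Reagents that add atoms: methyllithium, [Li]C; water, O
Why: Addition of MeLi to the nitrile stops at the N-lithio ketimine 15 (no second addition), and cold dilute acid should hydrolyse the imine to the methyl ketone while the aryl MOM ether and the alkenes survive.

Step 9
Reactants: 16 1-{2-fluoro-6-methoxy-4-(methoxymethoxy)-3-[(2R)-5-methyl-2-(prop-1-en-2-yl)hex-4-en-1-yl]phenyl}ethan-1-one
Product: 18 ({1-[2-fluoro-6-methoxy-4-(methoxymethoxy)-3-[(2R)-5-methyl-2-(prop-1-en-2-yl)hex-4-en-1-yl]phenyl]ethenyl}oxy)trimethylsilane, via lithium enolate 17 (not isolated)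
Conditions: LDA, THF, −78 °C; then TMSCl, −78 → 0 °C; non-aqueous work-up (pentane, filtration), used crude
Reagents that add atoms: chlorotrimethylsilane (TMSCl), C[Si](C)(C)Cl
Why: Kinetic enolisation with LDA (the methyl group is the only enolisable position) and O-silylation of the lithium enolate give the terminal silyl enol ether needed for the Mukaiyama aldol.

Step 10
Reactants: 18 ({1-[2-fluoro-6-methoxy-4-(methoxymethoxy)-3-[(2R)-5-methyl-2-(prop-1-en-2-yl)hex-4-en-1-yl]phenyl]ethenyl}oxy)trimethylsilane; 19 2-(methoxymethoxy)benzaldehyde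
Product: 22 (2S)-5-methoxy-7-(methoxymethoxy)-2-[2-(methoxymethoxy)phenyl]-8-[(2R)-5-methyl-2-(prop-1-en-2-yl)hex-4-en-1-yl]chroman-4-one, via trimethylsilyl aldolate 20 (not isolated), via tetrabutylammonium alkoxide 21 (not isolated)
Conditions: 19 (1.5 equiv), oxazaborolidinone from N-tosyl-D-tryptophan and n-BuB(OH)2 (20 mol %), EtCN, −78 °C; then n-Bu4N[Ph3SiF2] (0.5 equiv), THF, −78 °C → rt; pH 7 buffer
Reagents that add atoms: none
Why: The chiral boron Lewis acid activates aldehyde 19 and the terminal carbon of enol silane 18 adds through an open transition state to its Si face (C2–C3 bond), silyl transfer giving the β-silyloxy ketone 20; added fluoride then desilylates 20 and the ammonium alkoxide 21 attacks C8a of ring A in an intramolecular SNAr that expels fluoride (O1–C8a bond), so that the fluoride set free carries the cyclisation on. The closest known reaction types are the oxazaborolidinone-catalysed Mukaiyama aldol of methyl ketone enol silanes with aromatic aldehydes, its aldol–cyclisation variant that turns 1-methoxy-3-silyloxybutadienes into dihydropyranones, and the fluoride-catalysed SNAr etherification of silyl ethers with carbonyl-activated aryl fluorides. Ring C, the only ring closed, forms by 6-exo-trig addition of the alkoxide to C8a and loss of fluoride from a Meisenheimer anion stabilised by the coplanar C4 carbonyl. C2, the only new stereocentre, is set in the aldol stage by the catalyst through its choice of aldehyde face, and because the C2–O bond is never broken the ring closure occurs with retention and should give the 2S product. The step needs face selectivity (catalyst), closure at C8a–F and not at C5–OMe (fluoride is by far the better nucleofuge), and ring closure faster than retro-aldol or E1cB loss of the alkoxide; the fluoride ortho to the ketone, the low temperature and the substoichiometric fluoride serve the last point. The aldehyde is used in excess so that no enol silane is left when fluoride is added and no uncatalysed aldol can occur.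

Step 11
Reactants: 22 (2S)-5-methoxy-7-(methoxymethoxy)-2-[2-(methoxymethoxy)phenyl]-8-[(2R)-5-methyl-2-(prop-1-en-2-yl)hex-4-en-1-yl]chroman-4-one
Product: 23 kushenol R, (2S)-7-hydroxy-2-(2-hydroxyphenyl)-5-methoxy-8-[(2R)-5-methyl-2-(prop-1-en-2-yl)hex-4-en-1-yl]chroman-4-one
Conditions: 3 M aq. HCl/MeOH (1:6), 40 °C, stopped at full conversion
Reagents that add atoms: none
Why: Acid-catalysed acetal exchange (methanolysis of both aryl MOM ethers) frees the C7 and C2' phenols; warm dilute HCl in methanol should be too weak to protonate the lavandulyl alkenes, and C2 is configurationally stable in acid because ring opening needs the enolate.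

Compound list
1 | 2,6-difluoro-4-hydroxybenzonitrile | N#Cc1c(F)cc(O)cc1F | starting material
2 | 2,6-difluoro-4-(methoxymethoxy)benzonitrile | COCOc1cc(F)c(C#N)c(F)c1 | intermediate
3 | 2-fluoro-6-methoxy-4-(methoxymethoxy)benzonitrile | COCOc1cc(F)c(C#N)c(OC)c1 | intermediate
4 | (4S)-4-benzyl-1,3-oxazolidin-2-one | O=C1N[C@@H](Cc2ccccc2)CO1 | starting material
5 | 3-methylbut-2-enoyl chloride | CC(C)=CC(=O)Cl | starting material
6 | N-lithio derivative of (4S)-4-benzyl-1,3-oxazolidin-2-one | [Li]N1[C@@H](Cc2ccccc2)COC1=O | intermediate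
7 | (4S)-4-benzyl-3-(3-methylbut-2-enoyl)-1,3-oxazolidin-2-one | CC(C)=CC(=O)N1[C@@H](Cc2ccccc2)COC1=O | intermediate
8 | 1-bromo-3-methylbut-2-ene (prenyl bromide) | CC(C)=CCBr | starting material
9 | sodium (Z)-dienolate of 7 | C=C(C)/C=C(\[O-])N1[C@@H](Cc2ccccc2)COC1=O.[Na+] | intermediate
10 | (4S)-4-benzyl-3-[(2S)-5-methyl-2-(prop-1-en-2-yl)hex-4-enoyl]-1,3-oxazolidin-2-one | C=C(C)[C@H](CC=C(C)C)C(=O)N1[C@@H](Cc2ccccc2)COC1=O | intermediate
11 | (2S)-5-methyl-2-(prop-1-en-2-yl)hex-4-en-1-ol ((S)-lavandulol) | C=C(C)[C@H](CC=C(C)C)CO | intermediate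
12 | (2S)-5-methyl-2-(prop-1-en-2-yl)hex-4-en-1-yl trifluoromethanesulfonate | C=C(C)[C@H](CC=C(C)C)COS(=O)(=O)C(F)(F)F | intermediate
13 | [3-cyano-2-fluoro-4-methoxy-6-(methoxymethoxy)phenyl]lithium | COCOc1cc(OC)c(C#N)c(F)c1[Li] | intermediate
14 | 2-fluoro-6-methoxy-4-(methoxymethoxy)-3-[(2R)-5-methyl-2-(prop-1-en-2-yl)hex-4-en-1-yl]benzonitrile | C=C(C)[C@H](CC=C(C)C)Cc1c(OCOC)cc(OC)c(C#N)c1F | intermediate
15 | N-lithio ketimine of 16 | C=C(C)[C@H](CC=C(C)C)Cc1c(OCOC)cc(OC)c(C(C)=N[Li])c1F | intermediate
16 | 1-{2-fluoro-6-methoxy-4-(methoxymethoxy)-3-[(2R)-5-methyl-2-(prop-1-en-2-yl)hex-4-en-1-yl]phenyl}ethan-1-one | C=C(C)[C@H](CC=C(C)C)Cc1c(OCOC)cc(OC)c(C(C)=O)c1F | intermediate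
17 | lithium enolate of 16 | C=C(C)[C@H](CC=C(C)C)Cc1c(OCOC)cc(OC)c(C(=C)O[Li])c1F | intermediate
18 | trimethylsilyl enol ether of 16 | C=C(C)[C@H](CC=C(C)C)Cc1c(OCOC)cc(OC)c(C(=C)O[Si](C)(C)C)c1F | intermediate
19 | 2-(methoxymethoxy)benzaldehyde | O=Cc1ccccc1OCOC | starting material
20 | (3S)-1-{2-fluoro-6-methoxy-4-(methoxymethoxy)-3-[(2R)-5-methyl-2-(prop-1-en-2-yl)hex-4-en-1-yl]phenyl}-3-[2-(methoxymethoxy)phenyl]-3-(trimethylsilyloxy)propan-1-one | C=C(C)[C@H](CC=C(C)C)Cc1c(OCOC)cc(OC)c(C(=O)C[C@H](O[Si](C)(C)C)c2ccccc2OCOC)c1F | intermediate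
21 | tetrabutylammonium (1S)-alkoxide formed from 20 by loss of the silyl group | C=C(C)[C@H](CC=C(C)C)Cc1c(OCOC)cc(OC)c(C(=O)C[C@H]([O-])c2ccccc2OCOC)c1F.CCCC[N+](CCCC)(CCCC)CCCC | intermediate
22 | (2S)-5-methoxy-7-(methoxymethoxy)-2-[2-(methoxymethoxy)phenyl]-8-[(2R)-5-methyl-2-(prop-1-en-2-yl)hex-4-en-1-yl]chroman-4-one | C=C(C)[C@H](CC=C(C)C)Cc1c(OCOC)cc(OC)c2c1O[C@H](c1ccccc1OCOC)CC2=O | intermediate
23 | kushenol R, (2S)-7-hydroxy-2-(2-hydroxyphenyl)-5-methoxy-8-[(2R)-5-methyl-2-(prop-1-en-2-yl)hex-4-en-1-yl]chroman-4-one | C=C(C)[C@H](CC=C(C)C)Cc1c(O)cc(OC)c2c1O[C@H](c1ccccc1O)CC2=O | target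

Total step count: 11. Longest linear sequence: 9 steps (steps 3 to 11, from oxazolidinone 4); the ring-A branch from nitrile 1 runs over 7 steps.

Steps most likely to fail

1. Step 10. The alkoxide 21 may revert by retro-aldol before it closes the ring (loss of enantiopurity), may lose water by E1cB to the chalcone, or the boron catalyst may select the aldehyde face poorly with an ortho-alkoxy aldehyde and a hindered enol silane. The fallback separates the two bond formations and changes the mode of catalysis. It sets out from 18 and 19: SiCl4 activated by a chiral binaphthyldiamine-derived bisphosphoramide (Lewis-base catalysis, 5 mol %, CH2Cl2, −78 °C; the (S,S) enantiomer is assumed and would be confirmed on a benzaldehyde model) should give the trichlorosilyl aldolate F1, which cold aqueous NaHCO3 hydrolyses to the isolated (3S)-β-hydroxy ketone F2. After its enantiopurity is checked, F2 is cyclised in a separate step by intramolecular SNAr with Cs2CO3 in DMF at 0 °C, which comes back to the route at 22.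

2. Step 7. SN2 attack of the doubly ortho-substituted aryllithium on the β-branched triflate may be slow, so that loss of LiF from 13 (aryne formation) or ionisation of the homoallylic triflate competes. The fallback replaces the alkylation by a cross-coupling and sets out from 3 and 11. Aryllithium 13, generated as in step 7, is quenched with I2 to give 2-fluoro-3-iodo-6-methoxy-4-(methoxymethoxy)benzonitrile F3. Lavandulol 11 is converted with I2, PPh3 and imidazole into (3S)-3-(iodomethyl)-2,6-dimethylhepta-1,5-diene F4, and zinc dust with LiCl in THF inserts to give the alkylzinc iodide F5. Negishi coupling of F3 with F5 (Pd(OAc)2, SPhos, THF, rt) comes back to the route at 14.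

3. Step 11. Under acid the freed C7 phenol may add across the neighbouring isopropenyl group (chroman formation), or methanol may add to the alkenes before both acetals are cleaved. The fallback replaces Brønsted-acid methanolysis by Lewis-acid silyl transfer and sets out from 22. TMSOTf with 2,2'-bipyridyl in CH2Cl2/MeCN at 0 °C should convert both aryl MOM ethers into aryl trimethylsilyl ethers, giving the bis(trimethylsilyl) ether F6. F6 is hydrolysed with water in THF at rt under neutral conditions, which comes back to the route at 23.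

Further compounds
F1 | step 10 | (3S)-1-{2-fluoro-6-methoxy-4-(methoxymethoxy)-3-[(2R)-5-methyl-2-(prop-1-en-2-yl)hex-4-en-1-yl]phenyl}-3-[2-(methoxymethoxy)phenyl]-3-(trichlorosilyloxy)propan-1-one | C=C(C)[C@H](CC=C(C)C)Cc1c(OCOC)cc(OC)c(C(=O)C[C@H](O[Si](Cl)(Cl)Cl)c2ccccc2OCOC)c1F
F2 | step 10 | (3S)-1-{2-fluoro-6-methoxy-4-(methoxymethoxy)-3-[(2R)-5-methyl-2-(prop-1-en-2-yl)hex-4-en-1-yl]phenyl}-3-hydroxy-3-[2-(methoxymethoxy)phenyl]propan-1-one | C=C(C)[C@H](CC=C(C)C)Cc1c(OCOC)cc(OC)c(C(=O)C[C@H](O)c2ccccc2OCOC)c1F
F3 | step 7 | 2-fluoro-3-iodo-6-methoxy-4-(methoxymethoxy)benzonitrile | COCOc1cc(OC)c(C#N)c(F)c1I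
F4 | step 7 | (3S)-3-(iodomethyl)-2,6-dimethylhepta-1,5-diene | C=C(C)[C@H](CC=C(C)C)CI
F5 | step 7 | [(2S)-5-methyl-2-(prop-1-en-2-yl)hex-4-en-1-yl]zinc iodide | C=C(C)[C@H](CC=C(C)C)C[Zn]I
F6 | step 11 | (2S)-5-methoxy-8-[(2R)-5-methyl-2-(prop-1-en-2-yl)hex-4-en-1-yl]-7-(trimethylsilyloxy)-2-[2-(trimethylsilyloxy)phenyl]chroman-4-one | C=C(C)[C@H](CC=C(C)C)Cc1c(O[Si](C)(C)C)cc(OC)c2c1O[C@H](c1ccccc1O[Si](C)(C)C)CC2=O
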